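The ratio I want from these flasks is run time over the lifetime of E, which I call the turnover count.

    E + D → Z + J (k1 = 0.062 M⁻¹ min⁻¹)
    D + Z ⇌ D.Z, settled at all times (K2 = 6400 M⁻¹)
    D ⇌ Q (K3 = 0.51, k3 = 0.026 min⁻¹)
    E + J → E.J (k4 = 0.30 M⁻¹ min⁻¹)
    2 D → D2 (k5 = 0.027 M⁻¹ min⁻¹)

| flask | E | D | time |
|---|---|---|---|
| Monday's | 0.050 M | 0.150 M | 1.5 h |
| Tuesday's | 0.050 M | 0.300 M | 1.5 h |

* part of the E that has reacted at the end, Monday's
* part of the E that has reacted at the end, Tuesday's
* what raising the concentration of D from its lowest to its highest value here does to the part of the E that has reacted (changes below 5 percentage points count as none) (it falls / no change / it rises)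

- percentages count the E that a species holds: one E.J counts as two
- for a step with 2 of a species take k times the square, and two of it per event
- run time (Monday's): 1.5 h

The passing of D into Q relaxes, both ways together, with a half-life of 0.150 h on Tuesday's, and the run lasts ten times as long. I carry that to Monday's, since this step is first-order both ways. So I treat D and Q as balanced from the start, which is an approximation, and give free D the fraction 0.662 of its charge. With D held at that fraction, E decays pseudo-first-order in my reckoning.

I leave out two effects that pull opposite ways. D also goes to D2 and D.Z, which lowers the count. J takes a further E with a rate constant of 0.30 M⁻¹ min⁻¹, larger than the 0.062 M⁻¹ min⁻¹ of the first step, and that step raises the loss of E. I let them cancel.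

My table has two rows, Monday's and Tuesday's, and three columns: lifetime of E, turnover count, fraction of E gone. The turnover count is the run time divided by the lifetime of E under the first step with D at its balanced fraction, and the fraction gone is one minus the exponential of minus that count.

Monday's row reads 2.71 h, then 0.554, then 42.6 %. Tuesday's row reads 1.35 h, then 1.11, then 67.0 %.

Column against column, the count is twice as large on Tuesday's, but the fraction gone climbs by 24 percentage points. That is more than the 5 points that counts as a change, so my answer is: it rises.

The forecast gives 46 % for Monday's and 66 % for Tuesday's, and says it rises, on the grounds that “Doubling D still leaves about twice the free D”.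

The simulation gives 46.4 % on Monday's and 66.8 % on Tuesday's; it rises, by 20 points.

My fraction gone sits below Monday's flask by 3.9 points and above Tuesday's by 0.19 points. Neither flask is at rest at 1.5 h: E stands at 54 % of its charge on Monday's and 33 % on Tuesday's. Tuesday's flask left until 2.5 h has a count of 1.85, which gives 84.3 % gone, and it shows 81.8 %. At ten times the time, Monday's count is 5.54, which gives 99.6 %, and the flask shows 98.2 %. Over that stretch Monday's J falls from 19.4 % to 14.6 %, while E.J climbs from 27.0 % to 83.6 %.

The constants used here were set for the occasion; what happens was integrated by code.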